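**Plan**
- Retrosynthesis: the 4'-OH is masked as a SEM acetal. The C7–O(prenyl) and C5–O(methyl) aryl ether bonds are cut together, back to a 5,7-difluoroflavone. Ring C is then cut at O1–C2 and C3–C4 into a ring-A salicylaldehyde and a ring-B α-methoxy ketone.
- Enabling feature: C5 and C7 of ring A are ortho and para (through C4a) to the C4 carbonyl of the pyranone ring C, while C8 is meta. Fluorine at C5/C7 can therefore be exchanged for alkoxide and the C8 methoxy cannot.
- Forward: ring A starts as a fluorinated guaiacol whose only free ortho position is formylated. The ring oxygen is thus a phenol from the outset, and no choice between two ortho fluorines has to be made when ring C closes. Aldol union with the ring-B ketone, oxidation and cyclodehydration build ring C.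
- Ring A is then completed in one flask by prenyloxide at C7 followed by methoxide at C5, and fluoride frees the 4'-OH.
- Stereochemistry: the target has no stereocentre and no stereogenic double bond. The two aldol stereocentres are transient and are erased by oxidation and aromatisation.

Key step: step 9

Remark: since the target is achiral, the demand for a single enantiomer is met by the constitution alone. 3,5-Difluoro-2-methoxyphenylboronic acid (1) is assumed to be a catalogue compound.

**Route**

Step 1
Reactants: 1 3,5-difluoro-2-methoxyphenylboronic acid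
Product: 2 3,5-difluoro-2-methoxyphenol
Conditions: 30% aq. H2O2, NaOH (cat.), THF–H2O, 0 °C to rt; aq. HCl
Reagents that add atoms: hydrogen peroxide, OO
Why: ipso-hydroxylation of an arylboronic acid, in which hydroperoxide adds to boron and the aryl group migrates from boron to oxygen, so the hydroxyl should appear exactly where boron was.

Step 2
Reactants: 2 3,5-difluoro-2-methoxyphenol
Product: 4 4,6-difluoro-2-hydroxy-3-methoxybenzaldehyde, via ortho-hydroxymethyl phenol 3 (not isolated)
Conditions: MgCl2 (anhydrous), Et3N, (CH2O)n, MeCN, reflux; 1 M HCl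
Reagents that add atoms: paraformaldehyde (as formaldehyde), C=O
Why: magnesium-mediated ortho-formylation (Casnati–Skattebøl formylation), in which formaldehyde is delivered inside the magnesium phenoxide chelate to an ortho carbon only and the benzylic alcohol 3 is oxidised by a second formaldehyde through hydride transfer; C2 carries methoxy, so only C6 can react, and the C4–H between the two fluorines is out of reach of the chelate.

Step 3
Reactants: 4 4,6-difluoro-2-hydroxy-3-methoxybenzaldehyde
Product: 5 2-(benzyloxy)-4,6-difluoro-3-methoxybenzaldehyde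
Conditions: BnBr, K2CO3, DMF, rt
Reagents that add atoms: benzyl bromide, BrCc1ccccc1
Why: Williamson etherification of an acidic, hydrogen-bonded phenol, which should outpace any attack of the weakly nucleophilic phenoxide on a ring fluorine at room temperature.

Step 4
Reactants: 6 4-bromo-2-methoxyphenol
Product: 7 [2-[(4-bromo-2-methoxyphenoxy)methoxy]ethyl]trimethylsilane
Conditions: SEMCl, i-Pr2NEt, CH2Cl2, 0 °C to rt
Reagents that add atoms: 2-(trimethylsilyl)ethoxymethyl chloride, C[Si](C)(C)CCOCCl
Why: O-alkylation of the phenol by the chloromethyl ether (acetal protection), giving a group that is stable to organolithiums, enolates, hydrogenolysis and alkoxides.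

Step 5
Reactants: 7 [2-[(4-bromo-2-methoxyphenoxy)methoxy]ethyl]trimethylsilane; 8 N,2-dimethoxy-N-methylacetamide
Product: 10 2-methoxy-1-[3-methoxy-4-(2-trimethylsilylethoxymethoxy)phenyl]ethanone, via aryllithium 9 (not isolated)
Conditions: n-BuLi, THF, −78 °C; then 8, −78 to 0 °C; aq. NH4Cl
Reagents that add atoms: none
Why: bromine–lithium exchange is faster than deprotonation next to the alkoxy groups, and the aryllithium should add only once to the amide because the chelated tetrahedral adduct persists until the quench (Weinreb ketone synthesis).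

Step 6
Reactants: 10 2-methoxy-1-[3-methoxy-4-(2-trimethylsilylethoxymethoxy)phenyl]ethanone; 5 2-(benzyloxy)-4,6-difluoro-3-methoxybenzaldehyde
Product: 12 3-[2-(benzyloxy)-4,6-difluoro-3-methoxyphenyl]-3-hydroxy-2-methoxy-1-[3-methoxy-4-(2-trimethylsilylethoxymethoxy)phenyl]propan-1-one (racemic mixture of diastereomers), via lithium enolate 11 (not isolated)
Conditions: LiHMDS, THF, −78 °C; then 5, −78 °C; AcOH quench at −78 °C
Reagents that add atoms: none
Why: crossed aldol addition in which the ketone has one enolisable position and the aldehyde none, the chelated lithium (Z)-enolate should add to the electron-poor aldehyde at −78 °C far faster than it attacks a ring fluorine, and the diastereomer ratio does not matter because both stereocentres are removed in steps 7 and 8.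

Step 7
Reactants: 12 3-[2-(benzyloxy)-4,6-difluoro-3-methoxyphenyl]-3-hydroxy-2-methoxy-1-[3-methoxy-4-(2-trimethylsilylethoxymethoxy)phenyl]propan-1-one
Product: 13 1-[2-(benzyloxy)-4,6-difluoro-3-methoxyphenyl]-2-methoxy-3-[3-methoxy-4-(2-trimethylsilylethoxymethoxy)phenyl]propane-1,3-dione
Conditions: Dess–Martin periodinane, CH2Cl2, 0 °C to rt
Reagents that add atoms: none
Why: Dess–Martin oxidation of a benzylic β-hydroxy ketone to the 1,3-diketone under non-basic conditions, which should avoid retro-aldol cleavage and leave the SEM and benzyl ethers intact.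

Step 8
Reactants: 13 1-[2-(benzyloxy)-4,6-difluoro-3-methoxyphenyl]-2-methoxy-3-[3-methoxy-4-(2-trimethylsilylethoxymethoxy)phenyl]propane-1,3-dione
Product: 15 5,7-difluoro-3,8-dimethoxy-2-[3-methoxy-4-(2-trimethylsilylethoxymethoxy)phenyl]chromen-4-one, via hydroxyaryl diketone 14 (not isolated)
Conditions: H2 (1 atm), 10% Pd/C, EtOAc, rt; filter; then AcOH, NaOAc, 80 °C
Reagents that add atoms: none
Why: hydrogenolysis of the benzyl aryl ether frees the phenol, which should add to the distal ketone (6-exo-trig hemiketal) and lose water in buffered acetic acid to give the 4-pyranone, the cyclodehydration that ends a Baker–Venkataraman flavone synthesis; the electron-rich ring B stabilises the C2 oxocarbenium ion, so acid weak enough to spare the SEM acetal should suffice.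

Step 9
Reactants: 15 5,7-difluoro-3,8-dimethoxy-2-[3-methoxy-4-(2-trimethylsilylethoxymethoxy)phenyl]chromen-4-one; 16 3-methylbut-2-en-1-ol (prenol)
Product: 19 3,5,8-trimethoxy-2-[3-methoxy-4-(2-trimethylsilylethoxymethoxy)phenyl]-7-(3-methylbut-2-enyloxy)chromen-4-one, via potassium prenyloxide 17 (not isolated), via 7-prenyloxy-5-fluoroflavone 18 (not isolated)
Conditions: 16, KHMDS (1.0 equiv), THF, 0 °C; add to 15, THF–DMPU, −40 to 0 °C; then NaOMe (3 equiv, 25% in MeOH), 55 °C
Reagents that add atoms: sodium methoxide, C[O-].[Na+]
Why: Two addition–elimination (SNAr) substitutions run in sequence: potassium prenyloxide adds to C7, the Meisenheimer charge is carried through C4a into the C4 carbonyl and fluoride leaves, and sodium methoxide then does the same at C5. The closest known reaction type is alkoxide-for-fluoride exchange ortho and para to the carbonyl in fluorinated chromones, quinolones, xanthones and benzophenones. No ring is closed and no stereocentre is created; two aryl C–O bonds are formed. The step needs site selectivity (C7 before C5, C8 untouched) and chemoselectivity (ring A, not C2 of the pyranone): a loosely paired potassium alkoxide in a dipolar aprotic medium should prefer the para position over the peri position beside the carbonyl, the C8 methoxy is meta to C4=O and a poor leaving group, and the 2-aryl-3-methoxy substitution makes C2 a poor acceptor. Once the 7-alkoxy group is in place, its donation into the carbonyl slows the second exchange, so one equivalent of prenyloxide at low temperature should stop at 18, and the remaining C5 fluorine then needs an excess of the smaller methoxide and heat. The SEM acetal and the prenyl alkene are inert to alkoxide, and the prenyl ether is made directly from prenol, so no ring-A phenol is ever freed.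

Step 10
Reactants: 19 3,5,8-trimethoxy-2-[3-methoxy-4-(2-trimethylsilylethoxymethoxy)phenyl]-7-(3-methylbut-2-enyloxy)chromen-4-one
Product: 20 4'-hydroxy-3,5,8,3'-tetramethoxy-7-prenyloxyflavone
Conditions: TBAF (1 M in THF), THF–DMPU, 60 °C; aq. NH4Cl
Reagents that add atoms: none
Why: fluoride attacks silicon and the 2-silylethyl acetal fragments to fluorotrimethylsilane, ethene and formaldehyde (fluoride-induced SEM cleavage), which should release the 4'-phenol without affecting the prenyl ether or the methyl ethers.

**Compound list**

1 | 3,5-difluoro-2-methoxyphenylboronic acid | COc1c(F)cc(F)cc1B(O)O | starting material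
2 | 3,5-difluoro-2-methoxyphenol | COc1c(F)cc(F)cc1O | intermediate
3 | 3,5-difluoro-2-(hydroxymethyl)-6-methoxyphenol | COc1c(F)cc(F)c(CO)c1O | intermediate
4 | 4,6-difluoro-2-hydroxy-3-methoxybenzaldehyde | COc1c(F)cc(F)c(C=O)c1O | intermediate
5 | 2-(benzyloxy)-4,6-difluoro-3-methoxybenzaldehyde | COc1c(F)cc(F)c(C=O)c1OCc2ccccc2 | intermediate
6 | 4-bromo-2-methoxyphenol | COc1cc(Br)ccc1O | starting material
7 | [2-[(4-bromo-2-methoxyphenoxy)methoxy]ethyl]trimethylsilane | COc1cc(Br)ccc1OCOCC[Si](C)(C)C | intermediate
8 | N,2-dimethoxy-N-methylacetamide | COCC(=O)N(C)OC | starting material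
9 | [3-methoxy-4-(2-trimethylsilylethoxymethoxy)phenyl]lithium | COc1cc([Li])ccc1OCOCC[Si](C)(C)C | intermediate
10 | 2-methoxy-1-[3-methoxy-4-(2-trimethylsilylethoxymethoxy)phenyl]ethanone | COCC(=O)c1ccc(OCOCC[Si](C)(C)C)c(OC)c1 | intermediate
11 | lithium (Z)-2-methoxy-1-[3-methoxy-4-(2-trimethylsilylethoxymethoxy)phenyl]ethenolate | [Li]O/C(=C\OC)c1ccc(OCOCC[Si](C)(C)C)c(OC)c1 | intermediate
12 | 3-[2-(benzyloxy)-4,6-difluoro-3-methoxyphenyl]-3-hydroxy-2-methoxy-1-[3-methoxy-4-(2-trimethylsilylethoxymethoxy)phenyl]propan-1-one (racemic mixture of diastereomers) | COc1cc(C(=O)C(OC)C(O)c2c(F)cc(F)c(OC)c2OCc3ccccc3)ccc1OCOCC[Si](C)(C)C | intermediate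
13 | 1-[2-(benzyloxy)-4,6-difluoro-3-methoxyphenyl]-2-methoxy-3-[3-methoxy-4-(2-trimethylsilylethoxymethoxy)phenyl]propane-1,3-dione | COc1cc(C(=O)C(OC)C(=O)c2c(F)cc(F)c(OC)c2OCc3ccccc3)ccc1OCOCC[Si](C)(C)C | intermediate
14 | 1-(4,6-difluoro-2-hydroxy-3-methoxyphenyl)-2-methoxy-3-[3-methoxy-4-(2-trimethylsilylethoxymethoxy)phenyl]propane-1,3-dione | COc1cc(C(=O)C(OC)C(=O)c2c(F)cc(F)c(OC)c2O)ccc1OCOCC[Si](C)(C)C | intermediate
15 | 5,7-difluoro-3,8-dimethoxy-2-[3-methoxy-4-(2-trimethylsilylethoxymethoxy)phenyl]chromen-4-one | COc1cc(-c2oc3c(OC)c(F)cc(F)c3c(=O)c2OC)ccc1OCOCC[Si](C)(C)C | intermediate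
16 | 3-methylbut-2-en-1-ol (prenol) | CC(C)=CCO | starting material
17 | potassium 3-methylbut-2-en-1-olate | CC(C)=CC[O-].[K+] | intermediate
18 | 5-fluoro-3,8-dimethoxy-2-[3-methoxy-4-(2-trimethylsilylethoxymethoxy)phenyl]-7-(3-methylbut-2-enyloxy)chromen-4-one | COc1cc(-c2oc3c(OC)c(OCC=C(C)C)cc(F)c3c(=O)c2OC)ccc1OCOCC[Si](C)(C)C | intermediate
19 | 3,5,8-trimethoxy-2-[3-methoxy-4-(2-trimethylsilylethoxymethoxy)phenyl]-7-(3-methylbut-2-enyloxy)chromen-4-one | COc1cc(-c2oc3c(OC)c(OCC=C(C)C)cc(OC)c3c(=O)c2OC)ccc1OCOCC[Si](C)(C)C | intermediate
20 | 4'-hydroxy-3,5,8,3'-tetramethoxy-7-prenyloxyflavone | COc1cc(-c2oc3c(OC)c(OCC=C(C)C)cc(OC)c3c(=O)c2OC)ccc1O | target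

**Step count**

Total: 10 steps. Longest linear sequence: 8 steps (1, 2, 3, 6, 7, 8, 9, 10); the ring-B branch (steps 4 and 5) joins at step 6.

**Steps most likely to fail**

Step 9. Positional control may be lost in the first exchange: prenyloxide may attack the peri carbon C5 or substitute twice. Alkoxide may also add at C2 and open the pyranone, or methoxide may slowly dealkylate the prenyl ether during the heated second stage. The fallback inverts the order and the control element, and sets out from 15. With sodium methoxide (1.05 equiv) in toluene–THF at 0 °C, the sodium ion held by the C4 carbonyl should deliver methoxide to C5 and give 7-fluoro-3,5,8-trimethoxy-2-[3-methoxy-4-(2-trimethylsilylethoxymethoxy)phenyl]chromen-4-one F1, which is isolated. Its single remaining fluorine at C7 would then be displaced by potassium prenyloxide 17 in DMSO at 40 °C, so the prenyl ether never meets hot methoxide. The sequence returns to the route at 19.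

Step 8. The hemiketal may dehydrate incompletely in acid mild enough to keep the SEM acetal, or the acetal may be partly lost when the acid is strengthened. The fallback gives up the protecting group at this stage and sets out from 13. After hydrogenolysis to 14 as before, closure in AcOH containing conc. HCl at 90 °C should strip the SEM group and deliver 5,7-difluoro-2-(4-hydroxy-3-methoxyphenyl)-3,8-dimethoxychromen-4-one F2. Re-protection with SEMCl and i-Pr2NEt in CH2Cl2 returns to the route at 15.

Step 2. Formylation of a doubly fluorinated, electron-poor magnesium phenoxide may be slow, giving incomplete conversion or over-reaction of the benzylic alcohol stage to methoxymethyl by-products. The fallback transfers the carbon to the same ortho position by a sigmatropic shift and sets out from 2. Allylation (allyl bromide, K2CO3, acetone) should give 1-(allyloxy)-3,5-difluoro-2-methoxybenzene F3. Claisen rearrangement (N,N-diethylaniline, 190 °C) can end only at the free ortho carbon and should give 2-allyl-3,5-difluoro-6-methoxyphenol F4. Isomerisation of the double bond (PdCl2(MeCN)2 cat., CH2Cl2) should give 3,5-difluoro-6-methoxy-2-[(E)-prop-1-enyl]phenol F5, and ozonolysis (O3, CH2Cl2–MeOH, −78 °C; Me2S) returns to the route at 4.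

**Further compounds**

F1 | step 9 | 7-fluoro-3,5,8-trimethoxy-2-[3-methoxy-4-(2-trimethylsilylethoxymethoxy)phenyl]chromen-4-one | COc1cc(-c2oc3c(OC)c(F)cc(OC)c3c(=O)c2OC)ccc1OCOCC[Si](C)(C)C
F2 | step 8 | 5,7-difluoro-2-(4-hydroxy-3-methoxyphenyl)-3,8-dimethoxychromen-4-one | COc1cc(-c2oc3c(OC)c(F)cc(F)c3c(=O)c2OC)ccc1O
F3 | step 2 | 1-(allyloxy)-3,5-difluoro-2-methoxybenzene | C=CCOc1cc(F)cc(F)c1OC
F4 | step 2 | 2-allyl-3,5-difluoro-6-methoxyphenol | C=CCc1c(F)cc(F)c(OC)c1O
F5 | step 2 | 3,5-difluoro-6-methoxy-2-[(E)-prop-1-enyl]phenol | C/C=C/c1c(F)cc(F)c(OC)c1O
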